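**Analysis of the target**

The molecule is a 3,4-dihydronaphthalen-1(2H)-one (aromatic ring A, C4a–C8a, hydroxyls on C6 and C8; ring B, C1–C4). Its C4 carries a ketone carbon C9 bound to C1' of a resorcinol ring C (hydroxyls on C2' and C4'), and C6' of ring C is joined through the methylene C10 to C6'' of a 4-hydroxy-2-pyranone, ring D (O1'', C2''=O, C3'', C4''–OH, C5'', C6''). There are two adjacent stereocenters, the tertiary carbinol C3 (R) and the methine C4 (S); the C3 hydroxyl and the C4–C9 bond lie on the same face of ring B and the methyl group on the other. The C3 hydroxyl is β to both the C1 and the C9 carbonyl, so the compound is a double aldol: base can open C3–C4 by retro-aldol cleavage, and loss of water gives an enone that is the keto tautomer of a 1-naphthol, so dehydration is driven by aromatisation. C4–H is benzylic and α to C9 and can epimerise; C10–H2 is activated by ring C and by the vinylogous ester of ring D, and C5'' lies close enough to C9 for an aromatising condensation. Five hydroxyls are acidic (four phenols and one vinylogous acid), which calls for a single protecting group that leaves under neutral conditions. The difficulty is to bind the di-ortho-substituted ring C to C4 with the cis aldol relationship and in one absolute sense, without exposing the aldol to acid, base or heat, and with ring D already in place. The strategy rests on ring D: O1''–C2''–C3'' is an acetate unit and C4''–C5''–C6'' is the enol of a β-keto ester whose enol carbon C6'' bears C10, so the ring is an enol acetate folded back on its own ester and can be closed at C3''–C4''.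

**Retrosynthetic reasoning**

27 back to 26. The five acidic hydroxyls are uncovered last. All of them are traced back to benzyl ethers in 26, so that one neutral hydrogenolysis ends the synthesis and the free aldol never meets acid or base.

26 back to 25. The aldol formed by C3–OH and C9=O is the fragile core and is not carried through the route as such. The carbonyl oxygen on C9 and the O–H bond on C3 are exchanged for the C9=N–O–C3 bridge of the isoxazoline 25. The forward step is a reductive N–O cleavage with hydrolysis of the imine. The gain is that the ring fusion holds C3–O and C4–C9 cis and blocks retro-aldol cleavage, dehydration and C4 epimerisation until the second-last step.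

25 back to 24 and 23. The C1 carbonyl is taken back to a silyl-protected carbinol. With C1 as a ketone, the ring B alkene needed in the next cut would simply be a naphthol tautomer. A C1 stereocenter with a bulky silyl ether keeps ring B non-aromatic and is the one source of absolute configuration for C3 and C4. Forward, desilylation and oxidation erase it.

23 back to 22 and 21. Cutting C4–C9 and C3–O together splits the molecule between the two aryl ketones into the nitrile oxide 22 (rings C and D) and the dihydronaphthalene 21 (rings A and B). This cut is preferred to an aldol closure of ring B or an acylation at C4 because a concerted cycloaddition makes both bonds on one face, so the cis relationship is a consequence of mechanism and needs no organometallic reagent next to the pyranone. The forward reaction has to place oxygen on the fully substituted C3 and carbon on C4, and to add anti to the C1 silyloxy group.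

22 back to 14, 13, 12 and 11. The nitrile oxide carbon C9 is traced through the aldoxime 14 and the aldehyde 13 to the vinyl group of 12 and the bromine of 11. A halogen is the right placeholder for C9 during the construction of ring D: it is inert to everything used there, whereas a formyl group ortho to the side chain would condense with it.

11 back to 10 and 9 (the strategic cut). Ring D of 10 is opened at C3''–C4'' and not at the lactone C–O bond. The O1''–C6'' bond is then already present in the precursor, which is the stable enol acetate 9 and not a 3,5-dioxo acid that, next to an activated arene, tends toward carbocyclic aldol closures. The forward reaction must take a proton from the acetate methyl group in the presence of the more acidic C10–H2 and close a six-membered ring onto the ester; it needs the (Z) double bond of 9. It gains one ring and one C–C bond, creates no stereocenter and gives the aromatic hydroxypyranone directly. Benzylation of 10 to 11 then matches the other four ethers.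

9 back to 8, 5 and 6, then 4, 3, 1 and 2. The enol acetate 9 is the O-acetyl derivative of the β-keto ester 8. Compound 8 is the two-carbon homologue of the arylacetic acid 5 by acylation of 6 (through 7) and methanolysis. Acid 5 comes from ester 4, 4 from 3 by bromination at the position ortho to the side chain, and 3 from 1 and two equivalents of 2. All of this is routine, so the risk of the first half sits in the ring closure.

21 back to 20, 19, 18, 17, 16, 15 and 2. Ring B of 21 is opened at C3=C4 (ring-closing metathesis of diene 20). The silyl ether 20 comes from alcohol 19, whose C1 stereocenter is set by reagent-controlled methallylation of aldehyde 18. Compound 18 comes from bromide 17 by vinylation, 17 from 16 by formylation next to bromine, and 16 from 15 and two equivalents of 2.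

**Alternatives that were turned down**

Alternative 1: Ring C is cut at C2'–C3' and C1'–C6'. C3'–C6', C10 and ring D come from the symmetric bis(4-benzyloxy-2-oxo-2H-pyran-6-yl)methane A1, and C1' and C2' from the alkyne of the ethoxyethynyl ketone A2, in which C9 already sits on C4 of a C3-silylated tetralone. The forward key step is a thermal [4+2] addition of one pyranone of A1 (as diene) to the push–pull alkyne of A2, followed by decarboxylative retro-[4+2] to the arene A3.
- For it: high convergence; ring C is made with every substituent in place, with no halogenation and no one-carbon homologation; ring D costs nothing beyond A1; the polarities match (nucleophilic pyranone C3 with the alkoxy-bearing alkyne carbon).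
- Against it: pyranone–alkyne cycloadditions need strong heating, and A2 already holds the β-oxygenated ketone and the epimerisable C4–H flanked by an ynone, so elimination toward a naphthol and loss of C4 configuration are likely. The second pyranone of A3 is as good a diene as the first, so double addition must be held back by excess A1. A3 carries an ethyl ether at C2' whose removal needs boron halides, which the aldol will not tolerate. The C3/C4 stereochemistry of A2 is left unsolved.
- Comparison: Alternative 1 is stronger on convergence and on the step count to the ring C/D unit. The chosen route offers an end game without a high-temperature step once the stereocenters exist, uniform benzyl protection, and stereocenters made late by a cis-specific reaction.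

Alternative 2: C4–C9 and C3–O are cut together, giving the ring C/D nitrile oxide A4 and the 1-silyloxy-3-methyl-1,2-dihydronaphthalene A5. The forward key step is their 1,3-dipolar cycloaddition to the isoxazoline A6. A4, A5 and A6 are the same structures as 22, 21 and 23.
- For it: both bonds of the aldol form on one face in a single step; the hindered nitrile oxide resists dimerisation; the isoxazoline is a robust mask.
- Against it as the organising idea: all the risk falls on a late bimolecular reaction of two advanced, hindered partners. The styrene-type electronic preference (oxygen to benzylic C4) opposes the steric preference (oxygen to C3). Facial control comes from a stereocenter 1,3 to the reacting carbon. A5 is one ionisation from a naphthalene. The plan also says nothing about ring D, so A4 would have to be made through classical polyketo intermediates.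
- Comparison: on the union itself this alternative is as strong as the chosen plan, and the chosen route keeps it as step 17. It was turned down only as the place for the strategic investment. The chosen strategy adds a short entry to the ring C/D unit, with the unproven step early, on simple material and backed by a known fallback.

Alternative 3: Ring A is cut at C7–C8, C5–C6 and C8–C8a. The precursors are the ring B cyclohexene diazoketone A7, which already carries the ring C/D ketone on C4, and triisopropylsilyloxyacetylene A8. In the forward key step, irradiation of A7 (photochemical Wolff rearrangement) gives a vinylketene that adds A8 to a cyclobutenone; heating opens it and closes the six-membered ring to the phenol A9.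
- For it: the oxygenation pattern of ring A arises with full regiocontrol. Because ring A appears last, the C1 carbinol is not a labile benzylic position for most of the sequence, so the aromatisation problem of 21 does not arise; on that point this plan is stronger.
- Against it: the irradiated molecule contains an ortho-alkyl aryl ketone (C9 with C10–H2), which is prone to photoenolisation, and a 2-pyranone, which is itself photoactive. The thermal stage heats a β-silyloxy ketone. A7 needs three stereocenters on a cyclohexene built from scratch next to an epimerisable C4. The two ring A oxygens emerge differentiated, which the target does not need.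
- Comparison: Alternative 3 builds six aromatic carbons that can be bought. The chosen route buys rings A and C as resorcinols and spends its new chemistry on the six atoms of ring D.

Key step: step 6

Assumption: ring D is taken as the 4-hydroxy-2-pyranone tautomer drawn; locants C1–C10, C1'–C6' and O1''–C6'' are those of the analysis and are used for all intermediates.

**Route**

Step 1
Reactants: 1 methyl 2-(3,5-dihydroxyphenyl)acetate; 2 benzyl bromide
Product: 3 methyl 2-[3,5-bis(benzyloxy)phenyl]acetate
Conditions: 2 (2.2 equiv in all), K2CO3, DMF, rt → 60 °C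
Reagents that add atoms: benzyl bromide (second equivalent of 2), BrCc1ccccc1
Why: Twofold Williamson etherification, one equivalent of benzyl bromide per phenol; K2CO3 is too weak to deprotonate the ester α-CH2, so only O-alkylation is expected.

Step 2
Reactants: 3 methyl 2-[3,5-bis(benzyloxy)phenyl]acetate
Product: 4 methyl 2-[3,5-bis(benzyloxy)-2-bromophenyl]acetate
Conditions: NBS (1.0 equiv), MeCN, 0 °C → rt
Reagents that add atoms: N-bromosuccinimide, O=C1CCC(=O)N1Br
Why: Electrophilic aromatic bromination; the position next to the side chain is para to one benzyloxy group and ortho to the other and is less crowded than the site between the two ethers, so one equivalent should brominate the future C1'.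

Step 3
Reactants: 4 methyl 2-[3,5-bis(benzyloxy)-2-bromophenyl]acetate
Product: 5 2-[3,5-bis(benzyloxy)-2-bromophenyl]acetic acid
Conditions: LiOH·H2O, THF/MeOH/H2O, rt; then 1 M HCl
Reagents that add atoms: lithium hydroxide, [Li+].[OH-]
Why: Saponification; the aryl bromide and the benzyl ethers are inert to aqueous LiOH.

Step 4
Reactants: 5 2-[3,5-bis(benzyloxy)-2-bromophenyl]acetic acid; 6 Meldrum's acid
Product: 8 methyl 4-[3,5-bis(benzyloxy)-2-bromophenyl]-3-oxobutanoate, via acyl Meldrum's acid 7 (not isolated)
Conditions: DCC, DMAP, CH2Cl2, 0 °C → rt; filter, concentrate; MeOH, reflux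
Reagents that add atoms: methanol, CO
Why: Carbodiimide-mediated C-acylation of Meldrum's acid, then alcoholysis with decarboxylation, is the standard two-carbon homologation of an acid to a β-keto ester; no strong base meets the benzylic CH2.

Step 5
Reactants: 8 methyl 4-[3,5-bis(benzyloxy)-2-bromophenyl]-3-oxobutanoate
Product: 9 methyl (Z)-3-acetoxy-4-[3,5-bis(benzyloxy)-2-bromophenyl]but-2-enoate
Conditions: isopropenyl acetate (solvent), TsOH·H2O (cat.), 90 °C
Reagents that add atoms: isopropenyl acetate, CC(=C)OC(C)=O
Why: Acid-catalysed enol acetylation by acyl exchange; the hydrogen-bonded cis-enol toward the ester is the one acetylated, which should give the conjugated enol acetate with acetoxy and ester groups on the same side ((Z)), and any (E) isomer is removed by chromatography.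

Step 6
Reactants: 9 methyl (Z)-3-acetoxy-4-[3,5-bis(benzyloxy)-2-bromophenyl]but-2-enoate
Product: 10 6-[3,5-bis(benzyloxy)-2-bromobenzyl]-4-hydroxy-2H-pyran-2-one
Conditions: LiN(SiMe3)2 (2.2 equiv), THF, −78 °C (9 added slowly to the base) → 0 °C; then 1 M HCl
Reagents that add atoms: none
Why: Proposed new method: kinetic, carbonyl-directed deprotonation of the acetate CH3 by LiN(SiMe3)2 gives an ester enolate whose carbon C3'' is held by the (Z) double bond next to the methyl ester carbonyl C4''; addition–elimination there (intramolecular Claisen condensation of Dieckmann type) forms C3''–C4'', expels methoxide and leaves the pyran-2,4-dione, which is deprotonated at once to the aromatic pyranonate and released as 10 on acidification. The closest known reactions are the base-mediated closure of methyl O-acetylsalicylate to 4-hydroxycoumarin and the Dieckmann closure of α-acyloxy esters to tetronic acids; the new element is an acyclic enol acetate of a β-keto ester, with the O1''–C6'' bond already in place, as the pyranone precursor. Ring D closes in the 6-exo-trig mode at the ester carbonyl. No stereocenter is formed; the one geometric requirement is the (Z) double bond of 9, because the (E) isomer cannot bring C3'' and C4'' together. The step needs chemoselectivity between the acetate CH3 and the more acidic C10–H2: the C10 hydrogens lie trans to the ester carbonyl, so the chelation-assisted γ-deprotonation usual for enoates is not available, and slow addition of 9 to the base at −78 °C should favour the acetate enolate. The second equivalent of base is there only because 10 is acidic; a C10 dienolate, should it form, has a deactivated ester and can return to 9 by proton exchange with HN(SiMe3)2. The competing losses, fragmentation of the acetate enolate to a ketene and β-elimination of acetate from a C10 dienolate, should be slower than closure of a six-membered ring at low temperature. The aryl bromide is inert to the amide base and is carried on as the handle for C9.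

Step 7
Reactants: 10 6-[3,5-bis(benzyloxy)-2-bromobenzyl]-4-hydroxy-2H-pyran-2-one
Product: 11 4-(benzyloxy)-6-[3,5-bis(benzyloxy)-2-bromobenzyl]-2H-pyran-2-one
Conditions: BnOH, PPh3, DIAD, THF, 0 °C → rt
Reagents that add atoms: benzyl alcohol, OCc1ccccc1
Why: Mitsunobu O-alkylation; the vinylogous acid is a good pronucleophile and should react at the C4'' oxygen and not at C3'', giving the fifth benzyl ether.

Step 8
Reactants: 11 4-(benzyloxy)-6-[3,5-bis(benzyloxy)-2-bromobenzyl]-2H-pyran-2-one
Product: 12 4-(benzyloxy)-6-[3,5-bis(benzyloxy)-2-vinylbenzyl]-2H-pyran-2-one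
Conditions: tributyl(vinyl)stannane, Pd2(dba)3 (cat.), P(t-Bu)3 (cat.), CsF, dioxane, 90 °C
Reagents that add atoms: tributyl(vinyl)stannane, C=C[Sn](CCCC)(CCCC)CCCC
Why: Stille coupling with fluoride activation; the bulky electron-rich phosphine is chosen for the di-ortho-substituted, electron-rich bromide, and the absence of aqueous base spares the lactone and the acidic C10–H2.

Step 9
Reactants: 12 4-(benzyloxy)-6-[3,5-bis(benzyloxy)-2-vinylbenzyl]-2H-pyran-2-one
Product: 13 2,4-bis(benzyloxy)-6-{[4-(benzyloxy)-2-oxo-2H-pyran-6-yl]methyl}benzaldehyde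
Conditions: OsO4 (cat.), NaIO4, 2,6-lutidine, dioxane/H2O, rt
Reagents that add atoms: osmium tetroxide (oxygen carrier), O=[Os](=O)(=O)=O; sodium periodate (terminal oxidant), [Na+].[O-]I(=O)(=O)=O
Why: Lemieux–Johnson oxidation; the electron-rich styrene should be osmylated much faster than the cross-conjugated pyranone double bonds, and lutidine buffering limits over-oxidation. The aldehyde is used without storage because C5'' lies within reach of the new carbonyl.

Step 10
Reactants: 13 2,4-bis(benzyloxy)-6-{[4-(benzyloxy)-2-oxo-2H-pyran-6-yl]methyl}benzaldehyde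
Product: 14 (E)-2,4-bis(benzyloxy)-6-{[4-(benzyloxy)-2-oxo-2H-pyran-6-yl]methyl}benzaldehyde oxime
Conditions: NH2OH·HCl, NaOAc, EtOH/THF, rt
Reagents that add atoms: hydroxylamine hydrochloride, Cl.NO
Why: Oxime condensation under acetate buffer; the small nucleophile still reaches the hindered, electron-rich aldehyde, and the (E)-aldoxime is expected.

Step 11
Reactants: 15 5-bromobenzene-1,3-diol; 2 benzyl bromide
Product: 16 1,3-bis(benzyloxy)-5-bromobenzene
Conditions: 2 (2.2 equiv in all), K2CO3, DMF, 60 °C
Reagents that add atoms: benzyl bromide (second equivalent of 2), BrCc1ccccc1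
Why: Twofold Williamson etherification, one equivalent of benzyl bromide per phenol; the aryl bromide does not react under these conditions.

Step 12
Reactants: 16 1,3-bis(benzyloxy)-5-bromobenzene
Product: 17 2,4-bis(benzyloxy)-6-bromobenzaldehyde
Conditions: POCl3, DMF, 0 → 70 °C; then aq. NaOAc
Reagents that add atoms: N,N-dimethylformamide (formyl carbon), CN(C)C=O; water (carbonyl oxygen on hydrolysis), O
Why: Vilsmeier–Haack formylation; attack para to one benzyloxy group and ortho to the other, next to bromine, is favoured over the doubly flanked site between the ethers, which places CHO, Br and the ethers as needed for C1, C4a, C8 and C6.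

Step 13
Reactants: 17 2,4-bis(benzyloxy)-6-bromobenzaldehyde
Product: 18 2,4-bis(benzyloxy)-6-vinylbenzaldehyde
Conditions: tributyl(vinyl)stannane, Pd(PPh3)4 (cat.), toluene, 100 °C
Reagents that add atoms: tributyl(vinyl)stannane, C=C[Sn](CCCC)(CCCC)CCCC
Why: Stille coupling; oxidative addition is helped by the ortho formyl group, and the aldehyde is untouched under neutral conditions.

Step 14
Reactants: 18 2,4-bis(benzyloxy)-6-vinylbenzaldehyde
Product: 19 (R)-1-[2,4-bis(benzyloxy)-6-vinylphenyl]-3-methylbut-3-en-1-ol
Conditions: (+)-Ipc2BOMe, methallylmagnesium chloride, Et2O, 0 °C → rt; then 18, −78 °C → rt; then NaOH, H2O2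
Reagents that add atoms: methallylmagnesium chloride (delivered through (+)-B-methallyldiisopinocampheylborane), CC(=C)C[Mg]Cl
Why: Brown-type asymmetric methallylboration through a chair-like six-membered transition state; the isopinocampheyl groups derived from (−)-α-pinene direct the methallyl group to the Re face of the aldehyde, which for an aryl aldehyde gives the (R)-carbinol, the future C1. Oxidative work-up removes boron.

Step 15
Reactants: 19 (R)-1-[2,4-bis(benzyloxy)-6-vinylphenyl]-3-methylbut-3-en-1-ol
Product: 20 (R)-{1-[2,4-bis(benzyloxy)-6-vinylphenyl]-3-methylbut-3-enyloxy}(tert-butyl)dimethylsilane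
Conditions: TBSOTf, 2,6-lutidine, CH2Cl2, −78 → 0 °C
Reagents that add atoms: tert-butyldimethylsilyl trifluoromethanesulfonate, CC(C)(C)[Si](C)(C)OS(=O)(=O)C(F)(F)F
Why: Silylation of the hindered benzylic alcohol with the silyl triflate under amine base; the bulky silyl ether is both protection and the later facial control element, and the basic medium avoids ionisation of the electron-rich benzylic C–O bond.

Step 16
Reactants: 20 (R)-{1-[2,4-bis(benzyloxy)-6-vinylphenyl]-3-methylbut-3-enyloxy}(tert-butyl)dimethylsilane
Product: 21 (R)-[6,8-bis(benzyloxy)-3-methyl-1,2-dihydronaphthalen-1-yloxy](tert-butyl)dimethylsilane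
Conditions: second-generation Hoveyda–Grubbs catalyst (5 mol %), CH2Cl2, 40 °C
Reagents that add atoms: none
Why: Ring-closing metathesis of the styrene with the 1,1-disubstituted alkene closes ring B as the trisubstituted, arene-conjugated C3=C4 alkene with loss of ethylene; C1 is not involved. The medium is kept neutral because loss of silanol would aromatise ring B.

Step 17
Reactants: 14 (E)-2,4-bis(benzyloxy)-6-{[4-(benzyloxy)-2-oxo-2H-pyran-6-yl]methyl}benzaldehyde oxime; 21 (R)-[6,8-bis(benzyloxy)-3-methyl-1,2-dihydronaphthalen-1-yloxy](tert-butyl)dimethylsilane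
Product: 23 (1R,3R,4R)-6,8-bis(benzyloxy)-1-(tert-butyldimethylsilyloxy)-3-methyl-1,2,3,4-tetrahydronaphthalene bridged from C3 to C4 by O–N=C9(Ar) (cis-fused 2-isoxazoline; Ar = 2,4-bis(benzyloxy)-6-{[4-(benzyloxy)-2-oxo-2H-pyran-6-yl]methyl}phenyl; OSi trans to the ring oxygen), via nitrile oxide 22 (not isolated)
Conditions: PhI(OAc)2, CH2Cl2, 0 °C → rt; aq. NaHCO3 wash; then 21 (1.5 equiv), toluene, 60 °C
Reagents that add atoms: none
Why: Oxidation of the aldoxime by the hypervalent iodine reagent gives the di-ortho-substituted nitrile oxide 22, which is slow to dimerise; its concerted, suprafacial 1,3-dipolar cycloaddition to the trisubstituted alkene forms C4–C9 and C3–O on one face, which is the cis aldol relationship. Regiochemistry should follow the steric rule for trisubstituted alkenes (oxygen to the fully substituted C3, the hindered nitrile carbon to C4–H); the C1 silyloxy group, pushed pseudoaxial by the peri C8 ether, shields its own face, so addition anti to it should set C3 as (R) and C4 as (R) (the C4 descriptor becomes (S) once C9 is a ketone).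

Step 18
Reactants: 23 the isoxazoline silyl ether of step 17
Product: 24 (1R,3R,4R)-6,8-bis(benzyloxy)-3-methyl-1,2,3,4-tetrahydronaphthalen-1-ol bridged from C3 to C4 by O–N=C9(Ar) (Ar as in 23)
Conditions: Bu4NF, AcOH, THF, 0 °C → rt
Reagents that add atoms: none
Why: Fluoride-mediated desilylation buffered with AcOH; the isoxazoline keeps the aldol masked and C4 locked, so the mildly basic medium cannot cause retro-aldol cleavage or epimerisation.

Step 19
Reactants: 24 the isoxazoline alcohol of step 18
Product: 25 (3R,4R)-6,8-bis(benzyloxy)-3-methyl-3,4-dihydronaphthalen-1(2H)-one bridged from C3 to C4 by O–N=C9(Ar) (Ar as in 23)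
Conditions: Dess–Martin periodinane, pyridine, CH2Cl2, 0 °C → rt
Reagents that add atoms: none
Why: Dess–Martin oxidation of the secondary benzylic alcohol to the C1 ketone under buffered, non-acidic conditions; the C1 stereocenter is removed after it has done its work.

Step 20
Reactants: 25 the isoxazoline ketone of step 19
Product: 26 (3R,4S)-6,8-bis(benzyloxy)-4-{2,4-bis(benzyloxy)-6-[(4-benzyloxy-2-oxo-2H-pyran-6-yl)methyl]benzoyl}-3-hydroxy-3-methyl-3,4-dihydronaphthalen-1(2H)-one
Conditions: Mo(CO)6, MeCN/H2O, 70 °C
Reagents that add atoms: water, O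
Why: Reductive N–O cleavage of the isoxazoline by zerovalent molybdenum gives the β-hydroxy imine, which hydrolyses to the C9 ketone; neither C3 nor C4 is touched, so the cis aldol appears with retention. Near-neutral conditions are chosen because the product can lose water toward a naphthol.

Step 21
Reactants: 26 the penta-O-benzyl compound of step 20
Product: 27 (3R,4S)-4-{2,4-dihydroxy-6-[(4-hydroxy-2-oxo-2H-pyran-6-yl)methyl]benzoyl}-3,6,8-trihydroxy-3-methyl-3,4-dihydronaphthalen-1(2H)-one (CNP0197349.1)
Conditions: H2 (1 atm), Pd/C (10 wt %), EtOAc/MeOH, rt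
Reagents that add atoms: none
Why: Hydrogenolysis of the five benzyl ethers under neutral conditions; the aryl ketones become hydrogen-bonded to the ortho and peri hydroxyls as these are freed and the pyranone is reduced only slowly at 1 atm, so the reaction is stopped at complete debenzylation.

**Compound list**

1 | methyl 2-(3,5-dihydroxyphenyl)acetate | COC(=O)Cc1cc(O)cc(O)c1 | starting material
2 | benzyl bromide | BrCc1ccccc1 | starting material
3 | methyl 2-[3,5-bis(benzyloxy)phenyl]acetate | COC(=O)Cc1cc(OCc2ccccc2)cc(OCc2ccccc2)c1 | intermediate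
4 | methyl 2-[3,5-bis(benzyloxy)-2-bromophenyl]acetate | COC(=O)Cc1cc(OCc2ccccc2)cc(OCc2ccccc2)c1Br | intermediate
5 | 2-[3,5-bis(benzyloxy)-2-bromophenyl]acetic acid | OC(=O)Cc1cc(OCc2ccccc2)cc(OCc2ccccc2)c1Br | intermediate
6 | Meldrum's acid (2,2-dimethyl-1,3-dioxane-4,6-dione) | CC1(C)OC(=O)CC(=O)O1 | starting material
7 | 5-{2-[3,5-bis(benzyloxy)-2-bromophenyl]-1-hydroxyethylidene}-2,2-dimethyl-1,3-dioxane-4,6-dione (acyl Meldrum's acid, formed in the flask) | CC1(C)OC(=O)C(=C(O)Cc2cc(OCc3ccccc3)cc(OCc3ccccc3)c2Br)C(=O)O1 | intermediate
8 | methyl 4-[3,5-bis(benzyloxy)-2-bromophenyl]-3-oxobutanoate | COC(=O)CC(=O)Cc1cc(OCc2ccccc2)cc(OCc2ccccc2)c1Br | intermediate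
9 | methyl (Z)-3-acetoxy-4-[3,5-bis(benzyloxy)-2-bromophenyl]but-2-enoate | COC(=O)/C=C(/Cc1cc(OCc2ccccc2)cc(OCc2ccccc2)c1Br)OC(C)=O | intermediate
10 | 6-[3,5-bis(benzyloxy)-2-bromobenzyl]-4-hydroxy-2H-pyran-2-one | O=c1cc(O)cc(Cc2cc(OCc3ccccc3)cc(OCc3ccccc3)c2Br)o1 | intermediate
11 | 4-(benzyloxy)-6-[3,5-bis(benzyloxy)-2-bromobenzyl]-2H-pyran-2-one | O=c1cc(OCc2ccccc2)cc(Cc2cc(OCc3ccccc3)cc(OCc3ccccc3)c2Br)o1 | intermediate
12 | 4-(benzyloxy)-6-[3,5-bis(benzyloxy)-2-vinylbenzyl]-2H-pyran-2-one | C=Cc1c(OCc2ccccc2)cc(OCc2ccccc2)cc1Cc1cc(OCc2ccccc2)cc(=O)o1 | intermediate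
13 | 2,4-bis(benzyloxy)-6-{[4-(benzyloxy)-2-oxo-2H-pyran-6-yl]methyl}benzaldehyde | O=Cc1c(OCc2ccccc2)cc(OCc2ccccc2)cc1Cc1cc(OCc2ccccc2)cc(=O)o1 | intermediate
14 | (E)-2,4-bis(benzyloxy)-6-{[4-(benzyloxy)-2-oxo-2H-pyran-6-yl]methyl}benzaldehyde oxime | O/N=C/c1c(OCc2ccccc2)cc(OCc2ccccc2)cc1Cc1cc(OCc2ccccc2)cc(=O)o1 | intermediate
15 | 5-bromobenzene-1,3-diol (5-bromoresorcinol) | Oc1cc(O)cc(Br)c1 | starting material
16 | 1,3-bis(benzyloxy)-5-bromobenzene | Brc1cc(OCc2ccccc2)cc(OCc2ccccc2)c1 | intermediate
17 | 2,4-bis(benzyloxy)-6-bromobenzaldehyde | O=Cc1c(Br)cc(OCc2ccccc2)cc1OCc1ccccc1 | intermediate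
18 | 2,4-bis(benzyloxy)-6-vinylbenzaldehyde | C=Cc1cc(OCc2ccccc2)cc(OCc2ccccc2)c1C=O | intermediate
19 | (R)-1-[2,4-bis(benzyloxy)-6-vinylphenyl]-3-methylbut-3-en-1-ol | CC(=C)C[C@@H](O)c1c(C=C)cc(OCc2ccccc2)cc1OCc1ccccc1 | intermediate
20 | (R)-{1-[2,4-bis(benzyloxy)-6-vinylphenyl]-3-methylbut-3-enyloxy}(tert-butyl)dimethylsilane | CC(=C)C[C@@H](O[Si](C)(C)C(C)(C)C)c1c(C=C)cc(OCc2ccccc2)cc1OCc1ccccc1 | intermediate
21 | (R)-[6,8-bis(benzyloxy)-3-methyl-1,2-dihydronaphthalen-1-yloxy](tert-butyl)dimethylsilane | CC1=Cc2cc(OCc3ccccc3)cc(OCc3ccccc3)c2[C@H](O[Si](C)(C)C(C)(C)C)C1 | intermediate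
22 | 2,4-bis(benzyloxy)-6-{[4-(benzyloxy)-2-oxo-2H-pyran-6-yl]methyl}benzonitrile N-oxide (formed in the flask) | [O-][N+]#Cc1c(OCc2ccccc2)cc(OCc2ccccc2)cc1Cc1cc(OCc2ccccc2)cc(=O)o1 | intermediate
23 | (1R,3R,4R)-isoxazoline silyl ether: 6,8-bis(benzyloxy)-1-(tert-butyldimethylsilyloxy)-3-methyltetralin cis-fused at C3–C4 to a 2-isoxazoline (O on C3, C9=N on C4, ring C/D aryl on C9; OSi trans to the ring O) | C[C@@]12C[C@@H](O[Si](C)(C)C(C)(C)C)c3c(OCc4ccccc4)cc(OCc4ccccc4)cc3[C@@H]1C(=NO2)c1c(OCc2ccccc2)cc(OCc2ccccc2)cc1Cc1cc(OCc2ccccc2)cc(=O)o1 | intermediate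
24 | (1R,3R,4R)-isoxazoline alcohol: 23 with free C1–OH | C[C@@]12C[C@@H](O)c3c(OCc4ccccc4)cc(OCc4ccccc4)cc3[C@@H]1C(=NO2)c1c(OCc2ccccc2)cc(OCc2ccccc2)cc1Cc1cc(OCc2ccccc2)cc(=O)o1 | intermediate
25 | (3R,4R)-isoxazoline ketone: 24 with C1 as ketone | C[C@@]12CC(=O)c3c(OCc4ccccc4)cc(OCc4ccccc4)cc3[C@@H]1C(=NO2)c1c(OCc2ccccc2)cc(OCc2ccccc2)cc1Cc1cc(OCc2ccccc2)cc(=O)o1 | intermediate
26 | (3R,4S)-6,8-bis(benzyloxy)-4-{2,4-bis(benzyloxy)-6-[(4-benzyloxy-2-oxo-2H-pyran-6-yl)methyl]benzoyl}-3-hydroxy-3-methyl-3,4-dihydronaphthalen-1(2H)-one | C[C@@]1(O)CC(=O)c2c(OCc3ccccc3)cc(OCc3ccccc3)cc2[C@@H]1C(=O)c1c(OCc2ccccc2)cc(OCc2ccccc2)cc1Cc1cc(OCc2ccccc2)cc(=O)o1 | intermediate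
27 | (3R,4S)-4-{2,4-dihydroxy-6-[(4-hydroxy-2-oxo-2H-pyran-6-yl)methyl]benzoyl}-3,6,8-trihydroxy-3-methyl-3,4-dihydronaphthalen-1(2H)-one | C[C@@]1(O)CC(=O)c2c(O)cc(O)cc2[C@@H]1C(=O)c1c(O)cc(O)cc1Cc1cc(O)cc(=O)o1 | target

**Step count and least certain steps**

Total step count: 21. Longest linear sequence: 15 steps (steps 1–10, then 17–21); the ring A/B branch (steps 11–16) has 6 steps.

Step 6 (key step, proposed new method). Most likely failure: the base removes a proton from C10 and not from the acetate methyl group, and the resulting dienolate eliminates acetate; or the acetate enolate fragments to a ketene and the β-keto ester enolate before it closes, so that the acetyl group is simply lost. Both are plausible because C10–H2 is the thermodynamically more acidic site and the β-keto ester enolate is a good leaving group. Fallback by known chemistry, from 5 back to 10: acid 5 is converted with oxalyl chloride into 2-[3,5-bis(benzyloxy)-2-bromophenyl]acetyl chloride F1. F1 acylates the lithium dienolate of 2,2,6-trimethyl-4H-1,3-dioxin-4-one at its terminal carbon to give 6-{3-[3,5-bis(benzyloxy)-2-bromophenyl]-2-oxopropyl}-2,2-dimethyl-4H-1,3-dioxin-4-one F2. Heating F2 in toluene releases acetone and an acylketene, which is trapped by the enolised ketone oxygen to give 10. Ring D is then closed at O1''–C2''.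

Step 17. Most likely failure: the bimolecular cycloaddition between two hindered partners is slow; oxygen adds to the benzylic C4 (the electronic preference of a styrene) and not to C3; the remote C1 substituent discriminates the faces poorly; or 21 loses silanol and aromatises during prolonged heating. Fallback, from 18 back to 25, replacing steric control by chelation control: methallylboration of 18 with the enantiomeric borane gives (S)-1-[2,4-bis(benzyloxy)-6-vinylphenyl]-3-methylbut-3-en-1-ol F3, and ring-closing metathesis of the free alcohol gives (S)-6,8-bis(benzyloxy)-3-methyl-1,2-dihydronaphthalen-1-ol F4. Its bromomagnesium alkoxide (EtMgBr, CH2Cl2) binds nitrile oxide 22 and delivers the dipole oxygen to the nearer alkene carbon C3 on the face of the C1 oxygen, which should also accelerate the reaction, giving the (1S)-configured C1 epimer of alcohol 24 F5. Dess–Martin oxidation of F5 gives 25, where both C1 series converge.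

Step 20. Most likely failure: once the aldol is free with C1 already a ketone, water is lost toward the naphthol, C3–C4 opens by retro-aldol cleavage, or C4 epimerises through the imine–enamine tautomer before hydrolysis. Fallback, from 23 back to 26, changing the order so that the aldol is freed while C1 is still a carbinol and dehydration cannot aromatise ring B: N–O cleavage of 23 (Raney Ni, H2, B(OH)3, aqueous MeOH) gives (1R,3R,4S)-6,8-bis(benzyloxy)-4-{2,4-bis(benzyloxy)-6-[(4-benzyloxy-2-oxo-2H-pyran-6-yl)methyl]benzoyl}-1-(tert-butyldimethylsilyloxy)-3-methyl-1,2,3,4-tetrahydronaphthalen-3-ol F6. Buffered HF·pyridine gives the corresponding (1R,3R,4S)-1,2,3,4-tetrahydronaphthalene-1,3-diol F7, and Dess–Martin oxidation of its secondary benzylic alcohol alone gives 26.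

Step 21. Most likely failure: over-reduction (saturation of the C5''=C6'' bond of the pyranone, or hydrogenolysis at the benzylic C9 or C1 carbonyl) before the last hindered benzyl ethers are cleaved. Fallback, from 25 back to 27, removing the benzyl groups by Lewis acid while the aldol is still masked: BCl3 with pentamethylbenzene in CH2Cl2 at −78 °C converts 25 into the pentahydroxy isoxazoline ketone (25 without its five benzyl groups) F8, and N–O cleavage of F8 with Mo(CO)6 in aqueous MeCN gives 27 as the last step.

Step 9. Most likely failure: osmylation of the enol-ester double bond C5''=C6'' in competition with the styrene, which lowers the mass balance. Fallback, from 11 directly to 13 without 12: reductive carbonylation of the bromide (Pd(OAc)2, di(1-adamantyl)-n-butylphosphine, CO/H2, TMEDA, toluene, 100 °C) installs the formyl group in one step and uses no oxidant.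

**Further compounds**

F1 | step 6 | 2-[3,5-bis(benzyloxy)-2-bromophenyl]acetyl chloride | O=C(Cl)Cc1cc(OCc2ccccc2)cc(OCc2ccccc2)c1Br
F2 | step 6 | 6-{3-[3,5-bis(benzyloxy)-2-bromophenyl]-2-oxopropyl}-2,2-dimethyl-4H-1,3-dioxin-4-one | CC1(C)OC(=O)C=C(CC(=O)Cc2cc(OCc3ccccc3)cc(OCc3ccccc3)c2Br)O1
F3 | step 17 | (S)-1-[2,4-bis(benzyloxy)-6-vinylphenyl]-3-methylbut-3-en-1-ol | CC(=C)C[C@H](O)c1c(C=C)cc(OCc2ccccc2)cc1OCc1ccccc1
F4 | step 17 | (S)-6,8-bis(benzyloxy)-3-methyl-1,2-dihydronaphthalen-1-ol | CC1=Cc2cc(OCc3ccccc3)cc(OCc3ccccc3)c2[C@@H](O)C1
F5 | step 17 | (1S,3R,4R)-isoxazoline alcohol, the C1 epimer of 24 | C[C@@]12C[C@H](O)c3c(OCc4ccccc4)cc(OCc4ccccc4)cc3[C@@H]1C(=NO2)c1c(OCc2ccccc2)cc(OCc2ccccc2)cc1Cc1cc(OCc2ccccc2)cc(=O)o1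
F6 | step 20 | (1R,3R,4S)-6,8-bis(benzyloxy)-4-{2,4-bis(benzyloxy)-6-[(4-benzyloxy-2-oxo-2H-pyran-6-yl)methyl]benzoyl}-1-(tert-butyldimethylsilyloxy)-3-methyl-1,2,3,4-tetrahydronaphthalen-3-ol | C[C@@]1(O)C[C@@H](O[Si](C)(C)C(C)(C)C)c2c(OCc3ccccc3)cc(OCc3ccccc3)cc2[C@@H]1C(=O)c1c(OCc2ccccc2)cc(OCc2ccccc2)cc1Cc1cc(OCc2ccccc2)cc(=O)o1
F7 | step 20 | (1R,3R,4S)-6,8-bis(benzyloxy)-4-{2,4-bis(benzyloxy)-6-[(4-benzyloxy-2-oxo-2H-pyran-6-yl)methyl]benzoyl}-3-methyl-1,2,3,4-tetrahydronaphthalene-1,3-diol | C[C@@]1(O)C[C@@H](O)c2c(OCc3ccccc3)cc(OCc3ccccc3)cc2[C@@H]1C(=O)c1c(OCc2ccccc2)cc(OCc2ccccc2)cc1Cc1cc(OCc2ccccc2)cc(=O)o1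
F8 | step 21 | (3R,4R)-pentahydroxy isoxazoline ketone (25 without its five benzyl groups) | C[C@@]12CC(=O)c3c(O)cc(O)cc3[C@@H]1C(=NO2)c1c(O)cc(O)cc1Cc1cc(O)cc(=O)o1
F0 | step 9 | none | none
A1 | alternative 1 | bis(4-benzyloxy-2-oxo-2H-pyran-6-yl)methane | O=c1cc(OCc2ccccc2)cc(Cc2cc(OCc3ccccc3)cc(=O)o2)o1
A2 | alternative 1 | (3R,4S)-6,8-bis(benzyloxy)-3-(tert-butyldimethylsilyloxy)-4-(3-ethoxyprop-2-ynoyl)-3-methyl-3,4-dihydronaphthalen-1(2H)-one | C[C@@]1(O[Si](C)(C)C(C)(C)C)CC(=O)c2c(OCc3ccccc3)cc(OCc3ccccc3)cc2[C@@H]1C(=O)C#COCC
A3 | alternative 1 | (3R,4S)-protected target with C3–O-silyl, C2'–O-ethyl and four benzyl ethers | C[C@@]1(O[Si](C)(C)C(C)(C)C)CC(=O)c2c(OCc3ccccc3)cc(OCc3ccccc3)cc2[C@@H]1C(=O)c1c(OCC)cc(OCc2ccccc2)cc1Cc1cc(OCc2ccccc2)cc(=O)o1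
A4 | alternative 2 | 2,4-bis(benzyloxy)-6-{[4-(benzyloxy)-2-oxo-2H-pyran-6-yl]methyl}benzonitrile N-oxide (same structure as 22) | [O-][N+]#Cc1c(OCc2ccccc2)cc(OCc2ccccc2)cc1Cc1cc(OCc2ccccc2)cc(=O)o1
A5 | alternative 2 | (R)-[6,8-bis(benzyloxy)-3-methyl-1,2-dihydronaphthalen-1-yloxy](tert-butyl)dimethylsilane (same structure as 21) | CC1=Cc2cc(OCc3ccccc3)cc(OCc3ccccc3)c2[C@H](O[Si](C)(C)C(C)(C)C)C1
A6 | alternative 2 | (1R,3R,4R)-isoxazoline silyl ether (same structure as 23) | C[C@@]12C[C@@H](O[Si](C)(C)C(C)(C)C)c3c(OCc4ccccc4)cc(OCc4ccccc4)cc3[C@@H]1C(=NO2)c1c(OCc2ccccc2)cc(OCc2ccccc2)cc1Cc1cc(OCc2ccccc2)cc(=O)o1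
A7 | alternative 3 | ring B diazoketone: cyclohexene (C4a=C8a) with 2-diazoacetyl on C4a, tert-butyldimethylsilyloxy on C1 and C3, methyl on C3 and the ring C/D aroyl group on C4 (1R,3R,4S) | C[C@@]1(O[Si](C)(C)C(C)(C)C)C[C@@H](O[Si](C)(C)C(C)(C)C)C=C(C(=O)C=[N+]=[N-])[C@@H]1C(=O)c1c(OCc2ccccc2)cc(OCc2ccccc2)cc1Cc1cc(OCc2ccccc2)cc(=O)o1
A8 | alternative 3 | triisopropylsilyloxyacetylene | C#CO[Si](C(C)C)(C(C)C)C(C)C
A9 | alternative 3 | (1R,3R,4S)-tetralin with 8-hydroxy-6-(triisopropylsilyloxy) ring A, C1 and C3 tert-butyldimethylsilyl ethers and the benzylated ring C/D ketone on C4 | C[C@@]1(O[Si](C)(C)C(C)(C)C)C[C@@H](O[Si](C)(C)C(C)(C)C)c2c(O)cc(O[Si](C(C)C)(C(C)C)C(C)C)cc2[C@@H]1C(=O)c1c(OCc2ccccc2)cc(OCc2ccccc2)cc1Cc1cc(OCc2ccccc2)cc(=O)o1
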